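**Plan** (target numbered as bicyclo[3.2.1]oct-3-ene-2,8-dione, C1–C8)
- Retrosynthesis cuts C3=C4 (aldol condensation), then C1–C2 (Claisen acylation), then C5–allyl and C6–CH3 (conjugate addition and enolate allylation), and last C5–C8 together with C6–C7 in one (3+2) annulation.
- Enabling feature: the five-membered ring C1–C7–C6–C5–C8 is a cyclopentanone. Its carbonyl C8, α-carbon C1 and aryl-bearing β-carbon C7 are the three carbons of a cinnamate; C6 and C5 are the two carbons of an alkyne.
- Forward order: cyclopentenone ring first (the alkyne also brings C4 as a masked aldehyde), then methyl at C6 and allyl at C5, then the C2–C3 unit on C1, and last the six-membered enone ring C1–C2–C3=C4–C5–C8.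
- Stereochemistry: C7 from the chiral ligand on nickel in the annulation; C6 (methyl anti to aryl) and C5 (allyl anti to methyl) by substrate control; C1 stays epimerisable until the bridge closes and is fixed by the ring fusion.

Key step: step 2

Remark: in step 2 the ligand enantiomer is chosen to give the (S)-cyclopentenone.

Step 1
Reactants: 1 (E)-3-(3,4-dimethoxyphenyl)prop-2-enoic acid; 2 phenol
Product: 3 phenyl (E)-3-(3,4-dimethoxyphenyl)prop-2-enoate
Conditions: DCC, DMAP (cat.), CH2Cl2, 0 °C to rt
Reagents that add atoms: none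
Why: Steglich esterification should give the aryl ester whose phenoxide is the leaving group needed in step 2; no stereocentre is formed and the E-alkene is untouched.

Step 2
Reactants: 3 phenyl (E)-3-(3,4-dimethoxyphenyl)prop-2-enoate; 4 3,3-diethoxyprop-1-yne
Product: 5 (S)-2-(diethoxymethyl)-4-(3,4-dimethoxyphenyl)cyclopent-2-en-1-one
Conditions: Ni(cod)2 (10 mol %), BI-DIME (12 mol %; the antipode that leads to (S)-5), 2-propanol/toluene, 60 °C, slow addition of 4
Reagents that add atoms: none
Why: Proposed new method: zerovalent nickel should couple the enoate and the alkyne by oxidative cyclization, the β-carbon of 3 bonding to the unsubstituted alkyne terminus (the C6–C7 bond of the target) to give an oxanickelacycle whose nickel enolate is protonated by 2-propanol; the remaining alkenyl–nickel bond then adds to the phenyl ester carbonyl and phenoxide leaves (the C5–C8 bond), after which β-hydride elimination from the divalent nickel isopropoxide (giving acetone) and reductive elimination of phenol return zerovalent nickel. The closest known reaction type is the nickel/monophosphine-catalysed reductive (3+2) annulation of α,β-unsaturated phenyl esters with internal alkynes in 2-propanol, which gives racemic cyclopentenones, together with enantioselective nickel/BI-DIME reductive couplings of alkynes with carbonyl groups; new here are the terminal alkyne and the chiral ligand. The five-membered ring closes by a 5-exo-trig acyl substitution that follows the intermolecular C–C coupling, so the step is a formal (3+2) annulation. The only new stereocentre, the aryl-bearing carbon, is created in the oxidative cyclization inside the ligand sphere, so the P-chiral ligand should decide which enoate face is coupled. The step needs regioselectivity, which the steric difference between the CH terminus and the acetal-bearing terminus of 4 should secure (small end bonds to carbon, large end stays on nickel), and chemoselectivity against alkyne oligomerisation, which slow addition of 4 should secure.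

Step 3
Reactants: 5 (S)-2-(diethoxymethyl)-4-(3,4-dimethoxyphenyl)cyclopent-2-en-1-one
Product: 7 (2S,3R,4S)-2-(diethoxymethyl)-4-(3,4-dimethoxyphenyl)-3-methyl-2-(prop-2-en-1-yl)cyclopentan-1-one, via lithium enolate 6 (not isolated)
Conditions: Me2CuLi, Et2O, −78 °C; then DMPU, allyl bromide, −40 to 0 °C; aq. NH4Cl
Reagents that add atoms: lithium dimethylcuprate [Li+].C[Cu-]C; allyl bromide C=CCBr
Why: In this three-component conjugate addition/enolate alkylation the cuprate should add anti to the neighbouring aryl group (methyl trans to aryl), and the resulting tetrasubstituted enolate should be C-allylated anti to the new methyl group, which sets the quaternary centre with allyl trans to methyl.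

Step 4
Reactants: 7 (2S,3R,4S)-2-(diethoxymethyl)-4-(3,4-dimethoxyphenyl)-3-methyl-2-(prop-2-en-1-yl)cyclopentan-1-one
Product: 8 (2S,3R,4R,5S)-2-(diethoxymethyl)-4-(3,4-dimethoxyphenyl)-5-(methoxyacetyl)-3-methyl-2-(prop-2-en-1-yl)cyclopentan-1-one
Conditions: NaH, methyl methoxyacetate, THF, 0 to 45 °C; AcOH quench
Reagents that add atoms: methyl methoxyacetate COCC(=O)OC
Why: In this crossed Claisen condensation the only enolisable position of 7 is acylated by the activated α-alkoxy ester and deprotonation of the β-diketone drives the equilibrium; the new centre is epimerisable and should settle trans to the neighbouring aryl group, which is the configuration the bridge needs.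

Step 5
Reactants: 8 (2S,3R,4R,5S)-2-(diethoxymethyl)-4-(3,4-dimethoxyphenyl)-5-(methoxyacetyl)-3-methyl-2-(prop-2-en-1-yl)cyclopentan-1-one
Product: 11 kadsurenin D, via keto aldehyde 9 (not isolated), via aldol adduct 10 (not isolated)
Conditions: TsOH·H2O (20 mol %), acetone/H2O, rt; then toluene, 4 Å molecular sieves, 80 °C
Reagents that add atoms: none
Why: Acid should unmask the neopentyl aldehyde and then catalyse an intramolecular aldol condensation (6-(enolendo)-exo-trig) between the methoxymethyl ketone carbon and the aldehyde, the only enol that can reach the aldehyde through an unstrained ring, and dehydration gives the α-methoxy enone; C1 is fixed because only the epimer with the acyl group cis to the formyl group can cyclise, and the two transient centres are erased by the dehydration.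

**Compound list**
1 | (E)-3-(3,4-dimethoxyphenyl)prop-2-enoic acid | COc1ccc(/C=C/C(=O)O)cc1OC | starting material
2 | phenol | Oc1ccccc1 | starting material
3 | phenyl (E)-3-(3,4-dimethoxyphenyl)prop-2-enoate | COc1ccc(/C=C/C(=O)Oc2ccccc2)cc1OC | intermediate
4 | 3,3-diethoxyprop-1-yne | C#CC(OCC)OCC | starting material
5 | (S)-2-(diethoxymethyl)-4-(3,4-dimethoxyphenyl)cyclopent-2-en-1-one | O=C1C[C@H](c2ccc(OC)c(OC)c2)C=C1C(OCC)OCC | intermediate
6 | lithium (3R,4S)-2-(diethoxymethyl)-4-(3,4-dimethoxyphenyl)-3-methylcyclopent-1-en-1-olate | [Li+].[O-]C1=C(C(OCC)OCC)[C@H](C)[C@@H](c2ccc(OC)c(OC)c2)C1 | intermediate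
7 | (2S,3R,4S)-2-(diethoxymethyl)-4-(3,4-dimethoxyphenyl)-3-methyl-2-(prop-2-en-1-yl)cyclopentan-1-one | C=CC[C@]1(C(OCC)OCC)C(=O)C[C@H](c2ccc(OC)c(OC)c2)[C@H]1C | intermediate
8 | (2S,3R,4R,5S)-2-(diethoxymethyl)-4-(3,4-dimethoxyphenyl)-5-(methoxyacetyl)-3-methyl-2-(prop-2-en-1-yl)cyclopentan-1-one (drawn as the diketo tautomer) | C=CC[C@]1(C(OCC)OCC)C(=O)[C@@H](C(=O)COC)[C@H](c2ccc(OC)c(OC)c2)[C@H]1C | intermediate
9 | (1S,2R,3R,4S)-3-(3,4-dimethoxyphenyl)-4-(methoxyacetyl)-2-methyl-5-oxo-1-(prop-2-en-1-yl)cyclopentane-1-carbaldehyde | C=CC[C@]1(C=O)C(=O)[C@@H](C(=O)COC)[C@H](c2ccc(OC)c(OC)c2)[C@H]1C | intermediate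
10 | (1S,5S,6R,7R)-7-(3,4-dimethoxyphenyl)-4-hydroxy-3-methoxy-6-methyl-5-(prop-2-en-1-yl)bicyclo[3.2.1]octane-2,8-dione (epimers at C3 and C4, not defined) | C=CC[C@]12C(O)C(OC)C(=O)[C@H](C1=O)[C@H](c1ccc(OC)c(OC)c1)[C@H]2C | intermediate
11 | kadsurenin D, (1S,5S,6R,7R)-7-(3,4-dimethoxyphenyl)-3-methoxy-6-methyl-5-(prop-2-en-1-yl)bicyclo[3.2.1]oct-3-ene-2,8-dione | C=CC[C@]12C=C(OC)C(=O)[C@H](C1=O)[C@H](c1ccc(OC)c(OC)c1)[C@H]2C | target

Total step count: 5. Longest linear sequence: 5 steps (1 to 11).

**Steps most likely to fail**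

Step 2 (Proposed new method). What may go wrong: too little facial discrimination in the oxidative cyclization, oligomerisation of the terminal alkyne at zerovalent nickel, or transfer hydrogenation of the product enone. The fallback uses known chemistry, sets out from 1 and comes back at 5; it builds the ring by metathesis and sets the stereocentre with an auxiliary.
- Acid 1 is activated with pivaloyl chloride/Et3N and acylates the lithium salt of (R)-4-phenyloxazolidin-2-one to give (R)-3-[(E)-3-(3,4-dimethoxyphenyl)prop-2-enoyl]-4-phenyl-1,3-oxazolidin-2-one F1.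
- Vinylmagnesium bromide with CuBr·SMe2 in THF at −78 °C should add anti to the phenyl group of the chelated imide to give (R)-3-[(S)-3-(3,4-dimethoxyphenyl)pent-4-enoyl]-4-phenyl-1,3-oxazolidin-2-one F2.
- Me(MeO)NH·HCl/AlMe3 exchanges the auxiliary for the N-methoxy-N-methylamide, (S)-3-(3,4-dimethoxyphenyl)-N-methoxy-N-methylpent-4-enamide F3.
- 2-Lithio-3,3-diethoxyprop-1-ene (from 2-bromo-3,3-diethoxyprop-1-ene and t-BuLi) adds once to give (S)-2-(diethoxymethyl)-5-(3,4-dimethoxyphenyl)hepta-1,6-dien-3-one F4.
- Ring-closing metathesis with the second-generation Grubbs catalyst in CH2Cl2 at 40 °C should give 5.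

Step 5. What may go wrong: enolisation confined to the central carbon of the β-diketone so that the methoxymethyl carbon never attacks, acid-induced loss of the formyl group, or hydrolysis of the enol ether. The fallback sets out from 7 and comes back at 11; it builds the bridge in the reverse order (C3–C4 first and intermolecular, C1–C2 last and intramolecular).
- Mild acid hydrolysis of the acetal of 7 gives (1S,2R,3S)-3-(3,4-dimethoxyphenyl)-2-methyl-5-oxo-1-(prop-2-en-1-yl)cyclopentane-1-carbaldehyde F5.
- The lithium enolate of methyl methoxyacetate (LiN(i-Pr)2, THF, −78 °C) should add to the aldehyde in preference to the hindered ketone to give methyl 3-[(1S,2R,3S)-3-(3,4-dimethoxyphenyl)-2-methyl-5-oxo-1-(prop-2-en-1-yl)cyclopentyl]-3-hydroxy-2-methoxypropanoate F6.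
- TBSOTf/2,6-lutidine gives its tert-butyldimethylsilyl ether F7.
- LiN(SiMe3)2 in THF (−78 to 0 °C) should form the only ketone enolate and close the bridge by an intramolecular Claisen condensation to (1S,5S,6R,7R)-4-[(tert-butyldimethylsilyl)oxy]-7-(3,4-dimethoxyphenyl)-3-methoxy-6-methyl-5-(prop-2-en-1-yl)bicyclo[3.2.1]octane-2,8-dione F8.
- DBU should eliminate the silanol across C3–C4 to give 11.

Step 3. What may go wrong: β-elimination of ethoxide from the enolate, proton transfer between enolate and product leading to alkylation at the other α-carbon, or sluggish alkylation of the tetrasubstituted enolate. The fallback sets out from 5 and comes back at 7; it replaces the SN2 alkylation by a palladium-mediated allyl transfer under neutral conditions.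
- After the Me2CuLi addition the enolate is trapped on oxygen with allyl chloroformate at −78 °C to give prop-2-en-1-yl (3R,4S)-2-(diethoxymethyl)-4-(3,4-dimethoxyphenyl)-3-methylcyclopent-1-en-1-yl carbonate F9.
- Pd(PPh3)4 (cat.) in THF at rt should bring about the decarboxylative Tsuji–Trost allylation, again anti to the methyl group, to give 7.

Further compounds
F1 | step 2 | (R)-3-[(E)-3-(3,4-dimethoxyphenyl)prop-2-enoyl]-4-phenyl-1,3-oxazolidin-2-one | O=C1OC[C@@H](c2ccccc2)N1C(=O)/C=C/c1ccc(OC)c(OC)c1
F2 | step 2 | (R)-3-[(S)-3-(3,4-dimethoxyphenyl)pent-4-enoyl]-4-phenyl-1,3-oxazolidin-2-one | O=C1OC[C@@H](c2ccccc2)N1C(=O)C[C@@H](C=C)c1ccc(OC)c(OC)c1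
F3 | step 2 | (S)-3-(3,4-dimethoxyphenyl)-N-methoxy-N-methylpent-4-enamide | C=C[C@H](CC(=O)N(C)OC)c1ccc(OC)c(OC)c1
F4 | step 2 | (S)-2-(diethoxymethyl)-5-(3,4-dimethoxyphenyl)hepta-1,6-dien-3-one | C=C[C@H](CC(=O)C(=C)C(OCC)OCC)c1ccc(OC)c(OC)c1
F5 | step 5 | (1S,2R,3S)-3-(3,4-dimethoxyphenyl)-2-methyl-5-oxo-1-(prop-2-en-1-yl)cyclopentane-1-carbaldehyde | C=CC[C@]1(C=O)C(=O)C[C@H](c2ccc(OC)c(OC)c2)[C@H]1C
F6 | step 5 | methyl 3-[(1S,2R,3S)-3-(3,4-dimethoxyphenyl)-2-methyl-5-oxo-1-(prop-2-en-1-yl)cyclopentyl]-3-hydroxy-2-methoxypropanoate (side-chain centres not defined) | C=CC[C@]1(C(O)C(OC)C(=O)OC)C(=O)C[C@H](c2ccc(OC)c(OC)c2)[C@H]1C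
F7 | step 5 | methyl 3-[(tert-butyldimethylsilyl)oxy]-3-[(1S,2R,3S)-3-(3,4-dimethoxyphenyl)-2-methyl-5-oxo-1-(prop-2-en-1-yl)cyclopentyl]-2-methoxypropanoate (side-chain centres not defined) | C=CC[C@]1(C(O[Si](C)(C)C(C)(C)C)C(OC)C(=O)OC)C(=O)C[C@H](c2ccc(OC)c(OC)c2)[C@H]1C
F8 | step 5 | (1S,5S,6R,7R)-4-[(tert-butyldimethylsilyl)oxy]-7-(3,4-dimethoxyphenyl)-3-methoxy-6-methyl-5-(prop-2-en-1-yl)bicyclo[3.2.1]octane-2,8-dione (C3 and C4 not defined) | C=CC[C@]12C(O[Si](C)(C)C(C)(C)C)C(OC)C(=O)[C@H](C1=O)[C@H](c1ccc(OC)c(OC)c1)[C@H]2C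
F9 | step 3 | prop-2-en-1-yl (3R,4S)-2-(diethoxymethyl)-4-(3,4-dimethoxyphenyl)-3-methylcyclopent-1-en-1-yl carbonate | C=CCOC(=O)OC1=C(C(OCC)OCC)[C@H](C)[C@@H](c2ccc(OC)c(OC)c2)C1
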